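Retrosynthetic overview
- Numbering (drimane type): ring A = C1, C2, C3(OH), C4(Me2), C5, C10(H). Ring B = C5=C6, C7, C8(Me), C9(Me, C11H2OAr), C10. The last bonds made are C11–OAr (Mitsunobu with isofraxidin), C3–H (ketone reduction) and the second C4–CH3 (α-methylation of a dienolate).
- Enabling feature: the ring-fusion carbon C5 carries an alkene C5=C6 that is exocyclic to ring A and endocyclic to ring B, next to C4 and the oxygenated C3. At the dienol level, C3(OSi)=C4(Me)–C5=C6 is the heteroannular diene that a vinylallene Diels–Alder reaction leaves behind.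
- Key disconnection: C1–C2 and C5–C10 at once, back to the open-chain tetraene 18, H2C2=C3(OTES)–C4(Me)=C5=C6H–C7–C8–C9–C10H=C1H2. Rings A and B form together, and no ring is present before.
- The allene axis alone fixes C10. It comes from an (R)-propargylic mesylate by anti SN2' attack of methylcopper, and the carbinol comes from asymmetric transfer hydrogenation of ynone 15 (acid 11 + siloxyenyne 13).
- C8 is bought with (R)-methyl hydrogen 3-methylglutarate. C9 is set on a temporary δ-lactone ring by two enolate alkylations, and i-Bu2AlH/Wittig then opens this ring to the vinyl group and the C6 alcohol.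

Key step: step 12

Remark: 1, 12 and 24 (isofraxidin) are taken as commercial; the allene axis of 18 is written in SMILES in the extended tetrahedral notation and is named (Ra) in the text.

Step 1
Reactants: 1 (R)-methyl hydrogen 3-methylglutarate
Product: 3 (S)-4-methyltetrahydro-2H-pyran-2-one, via hydroxy acid 2 (not isolated)
Conditions: LiBH4 (2.5 equiv), THF, 0 °C to rt; then 2 M HCl, rt
Reagents that add atoms: none
Why: Chemoselective hydride reduction of the ester beside the unreactive lithium carboxylate followed by acid-induced lactonization, which leaves the stereocentre (future C8) untouched, its descriptor changing from R to S only through the new ranking of the two arms.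

Step 2
Reactants: 3 (S)-4-methyltetrahydro-2H-pyran-2-one
Product: 5 (3R,4S)-3,4-dimethyltetrahydro-2H-pyran-2-one, via lithium enolate 4 (not isolated)
Conditions: LiN(i-Pr)2 (LDA), THF, −78 °C; MeI, −78 to −40 °C
Reagents that add atoms: lithium diisopropylamide [Li]N(C(C)C)C(C)C (lithium of 4); iodomethane CI
Why: Lactone enolate alkylation in which MeI enters anti to the C8 methyl group, although this centre is planarized again in step 3 and its configuration does not matter.

Step 3
Reactants: 5 (3R,4S)-3,4-dimethyltetrahydro-2H-pyran-2-one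
Product: 7 (3S,4S)-3-[(benzyloxy)methyl]-3,4-dimethyltetrahydro-2H-pyran-2-one, via lithium enolate 6 (not isolated)
Conditions: LiN(i-Pr)2 (LDA), THF–DMPU, −78 °C; BnOCH2Cl, −78 to −20 °C
Reagents that add atoms: lithium diisopropylamide [Li]N(C(C)C)C(C)C (lithium of 6); benzyl chloromethyl ether ClCOCc1ccccc1
Why: Second lactone enolate alkylation that creates quaternary C9: allylic 1,2-strain with the enolate methyl group turns the C8 methyl group pseudoaxial, so BnOCH2Cl attacks the opposite face and the two methyl groups end up cis, as is well known for 2,3-dimethylcyclohexanone enolates.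

Step 4
Reactants: 7 (3S,4S)-3-[(benzyloxy)methyl]-3,4-dimethyltetrahydro-2H-pyran-2-one
Product: 8 (3S,4S)-3-[(benzyloxy)methyl]-3,4-dimethyltetrahydro-2H-pyran-2-ol (lactol, both anomers)
Conditions: i-Bu2AlH (1.1 equiv), CH2Cl2, −78 °C; aq. potassium sodium tartrate
Reagents that add atoms: none
Why: Partial reduction of a lactone with i-Bu2AlH, which stops at the stable tetrahedral aluminate at low temperature and touches no stereocentre of the target.

Step 5
Reactants: 8 lactol
Product: 9 (3S,4S)-4-[(benzyloxy)methyl]-3,4-dimethylhex-5-en-1-ol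
Conditions: Ph3PCH3Br, KOt-Bu, THF, 0 °C to reflux
Reagents that add atoms: methyltriphenylphosphonium bromide C[P+](c1ccccc1)(c1ccccc1)c1ccccc1.[Br-]
Why: Wittig methylenation of the hydroxy aldehyde tautomer of the lactol opens the temporary ring, makes the C10=C1 vinyl group and frees the C6 alcohol, and the quaternary α-carbon rules out epimerization.

Step 6
Reactants: 9 (3S,4S)-4-[(benzyloxy)methyl]-3,4-dimethylhex-5-en-1-ol
Product: 11 (3S,4S)-4-[(benzyloxy)methyl]-3,4-dimethylhex-5-enoic acid, via aldehyde 10 (not isolated)
Conditions: TEMPO (cat.), PhI(OAc)2 (2.2 equiv), MeCN–H2O, rt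
Reagents that add atoms: water O
Why: Oxoammonium (TEMPO) oxidation of the primary alcohol through the aldehyde hydrate to the acid, conditions that leave the terminal alkene and the benzyl ether alone.

Step 7
Reactants: 12 but-3-yn-2-one
Product: 13 2-(triethylsilyloxy)but-1-en-3-yne
Conditions: Et3SiOTf, Et3N, Et2O, −78 to 0 °C
Reagents that add atoms: triethylsilyl trifluoromethanesulfonate CC[Si](CC)(CC)OS(=O)(=O)C(F)(F)F
Why: Soft enolization of a methyl ketone with a silyl triflate and an amine, which can only give the terminal enol ether because the alkynyl side has no α-hydrogen.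

Step 8
Reactants: 11 (3S,4S)-4-[(benzyloxy)methyl]-3,4-dimethylhex-5-enoic acid; 13 2-(triethylsilyloxy)but-1-en-3-yne
Product: 15 (7S,8S)-8-[(benzyloxy)methyl]-7,8-dimethyl-2-(triethylsilyloxy)deca-1,9-dien-3-yn-5-one, via acid chloride 14 (not isolated)
Conditions: (COCl)2, DMF (cat.), CH2Cl2, 0 °C, evaporation; then 13, PdCl2(PPh3)2 (2 mol %), CuI (4 mol %), Et3N (1.2 equiv), THF, rt, degassed
Reagents that add atoms: oxalyl chloride ClC(=O)C(=O)Cl (chlorine of 14)
Why: Acyl Sonogashira coupling of the freshly made acid chloride with the terminal alkyne, a mild ynone synthesis that tolerates the silyl enol ether and forms the C5–C6 bond.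

Step 9
Reactants: 15 ynone
Product: 16 (5R,7S,8S)-8-[(benzyloxy)methyl]-7,8-dimethyl-2-(triethylsilyloxy)deca-1,9-dien-3-yn-5-ol
Conditions: Ru[(R,R)-TsDPEN](p-cymene) (2 mol %), i-PrOH, rt
Reagents that add atoms: none
Why: Noyori asymmetric transfer hydrogenation of an alkynyl ketone, in which the catalyst places the alkyne where an aryl group would sit so that the (R,R)-ligand gives the (R)-carbinol at C6 irrespective of the remote centres C8 and C9.

Step 10
Reactants: 16 (R)-propargylic alcohol
Product: 17 (5R,7S,8S)-8-[(benzyloxy)methyl]-7,8-dimethyl-2-(triethylsilyloxy)deca-1,9-dien-3-yn-5-yl methanesulfonate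
Conditions: MsCl, Et3N, CH2Cl2, −78 to −30 °C; used at once
Reagents that add atoms: methanesulfonyl chloride CS(=O)(=O)Cl
Why: O-Sulfonylation that does not touch the C6–O bond and so keeps the (R) configuration while making the leaving group for the SN2' step.

Step 11
Reactants: 17 propargylic mesylate
Product: 18 (Ra,7S,8S)-8-[(benzyloxy)methyl]-3,7,8-trimethyl-2-(triethylsilyloxy)deca-1,3,4,9-tetraene (2-siloxy vinylallene)
Conditions: MeMgBr, CuBr·SMe2, LiBr, THF, −70 to −40 °C; filtration through Et3N-deactivated silica
Reagents that add atoms: methylmagnesium bromide C[Mg]Br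
Why: anti-Selective SN2' displacement of a propargylic sulfonate by a methylcopper reagent, the standard route to vinylallenes from enynyl carbinols, which puts the first methyl group on C4 and turns the (R) centre at C6 into the (Ra) axis.

Step 12
Reactants: 18 2-siloxy vinylallene
Product: 19 (1R,2S,8aR)-1-[(benzyloxy)methyl]-1,2,5-trimethyl-6-(triethylsilyloxy)-1,2,3,7,8,8a-hexahydronaphthalene (8S,9R,10R in the numbering of the overview)
Conditions: toluene (0.02 M), BHT (cat.), Et3N (0.1 equiv), sealed tube, 130 °C
Reagents that add atoms: none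
Why: Heating brings the s-cis diene C2=C3–C4=C5 of the vinylallene over the C10=C1 vinyl group, and a concerted suprafacial (4+2) cycloaddition forms C1–C2 and C5–C10 together, leaving the orthogonal allene π bond as the C5=C6 alkene and C3=C4 as the silyl enol ether. The closest known reaction type is the intramolecular Diels–Alder reaction of vinylallenes tethered through the allene terminus to unactivated alkenes, which gives heteroannular hexalin dienes. Ring A (C1, C2, C3, C4, C5, C10) closes as the cycloadduct ring and ring B (C5 to C10) as the tether ring over the three-atom link C7–C8–C9, with the tether exo to the diene, the only arrangement this short link allows. C10 is the only new stereocentre and is controlled by the allene axis: C7 stands perpendicular to the diene plane, the alkene can reach only the diene face that carries C7, and the (Ra) axis is thereby translated into (10R), with H-10 trans to the C9 methyl group. The existing centres reinforce this, because the chair-like tether then holds the C8 methyl and the CH2OBn group equatorial and only the C9 methyl axial. The step needs (4+2) periselectivity with an unactivated dienophile, which is secured by the strain released from the allene, the gem-dialkyl effect of quaternary C9 and the 2,3-disubstitution that favours the s-cis diene, while the unsubstituted C2 terminus excludes the 1,5-hydrogen shift typical of vinylallenes.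

Step 13
Reactants: 19 bicyclic silyl dienol ether
Product: 21 (4aR,5R,6S)-5-[(benzyloxy)methyl]-1,1,5,6-tetramethyl-3,4,4a,5,6,7-hexahydronaphthalen-2(1H)-one, via lithium dienolate 20 (not isolated)
Conditions: MeLi, THF, 0 °C; then MeI, DMPU, −78 to 0 °C
Reagents that add atoms: methyllithium [Li]C (lithium of 20); iodomethane CI
Why: Regiospecific lithium enolate generation from a silyl enol ether with MeLi followed by α-alkylation of the extended dienolate (deconjugative methylation as in 4,4-dimethyl-5-en-3-one steroids), which completes C4 and, without any equilibrating base, leaves H-10 untouched.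

Step 14
Reactants: 21 4,4-dimethyl-5-en-3-one
Product: 22 (2S,4aR,5R,6S)-5-[(benzyloxy)methyl]-1,1,5,6-tetramethyl-1,2,3,4,4a,5,6,7-octahydronaphthalen-2-ol (axial 3β-OH)
Conditions: LiBH(s-Bu)3 (L-Selectride), THF, −78 °C; then aq. NaOH, H2O2
Reagents that add atoms: none
Why: Equatorial attack of the bulky trialkylborohydride on chair ring A (H-10 axial, C9 equatorial) should deliver hydride to the α face and give the axial 3β (3S) alcohol, as with 4,4-dimethyl-3-oxo triterpenoids.

Step 15
Reactants: 22 benzyl ether alcohol
Product: 23 (2S,4aR,5R,6S)-5-(hydroxymethyl)-1,1,5,6-tetramethyl-1,2,3,4,4a,5,6,7-octahydronaphthalen-2-ol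
Conditions: Li, NH3 (l), THF, −78 °C; then NH4Cl
Reagents that add atoms: none
Why: Dissolving-metal (Birch-type) cleavage of the benzyl ether, which spares the isolated trisubstituted alkene and all stereocentres.

Step 16
Reactants: 23 diol; 24 isofraxidin (7-hydroxy-6,8-dimethoxy-2H-chromen-2-one)
Product: 25 7-{[(1R,2S,6S,8aR)-6-hydroxy-1,2,5,5-tetramethyl-1,2,3,5,6,7,8,8a-octahydronaphthalen-1-yl]methoxy}-6,8-dimethoxy-2H-chromen-2-one (CNP0110107.1)
Conditions: 24 (1.3 equiv), PPh3, DIAD, toluene (1 M), 0 to 60 °C, ultrasound
Reagents that add atoms: none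
Why: Mitsunobu etherification in which the acidic phenol 24 displaces the oxyphosphonium group at primary C11, while the axial C3 hydroxyl next to quaternary C4 is too hindered to be substituted, and no stereocentre takes part.

Compound list
1 | (R)-methyl hydrogen 3-methylglutarate | COC(=O)C[C@H](C)CC(=O)O | starting material
2 | (S)-5-hydroxy-3-methylpentanoic acid | OCC[C@H](C)CC(=O)O | intermediate
3 | (S)-4-methyltetrahydro-2H-pyran-2-one | O=C1C[C@@H](C)CCO1 | intermediate
4 | lithium enolate of 3 | [Li]OC1=C[C@@H](C)CCO1 | intermediate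
5 | (3R,4S)-3,4-dimethyltetrahydro-2H-pyran-2-one | O=C1[C@H](C)[C@@H](C)CCO1 | intermediate
6 | lithium enolate of 5 | [Li]OC1=C(C)[C@@H](C)CCO1 | intermediate
7 | (3S,4S)-3-[(benzyloxy)methyl]-3,4-dimethyltetrahydro-2H-pyran-2-one | O=C1[C@](C)(COCc2ccccc2)[C@@H](C)CCO1 | intermediate
8 | (3S,4S)-3-[(benzyloxy)methyl]-3,4-dimethyltetrahydro-2H-pyran-2-ol (both anomers) | OC1[C@](C)(COCc2ccccc2)[C@@H](C)CCO1 | intermediate
9 | (3S,4S)-4-[(benzyloxy)methyl]-3,4-dimethylhex-5-en-1-ol | OCC[C@H](C)[C@@](C)(COCc1ccccc1)C=C | intermediate
10 | (3S,4S)-4-[(benzyloxy)methyl]-3,4-dimethylhex-5-enal | O=CC[C@H](C)[C@@](C)(COCc1ccccc1)C=C | intermediate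
11 | (3S,4S)-4-[(benzyloxy)methyl]-3,4-dimethylhex-5-enoic acid | OC(=O)C[C@H](C)[C@@](C)(COCc1ccccc1)C=C | intermediate
12 | but-3-yn-2-one | CC(=O)C#C | starting material
13 | 2-(triethylsilyloxy)but-1-en-3-yne | C=C(O[Si](CC)(CC)CC)C#C | intermediate
14 | (3S,4S)-4-[(benzyloxy)methyl]-3,4-dimethylhex-5-enoyl chloride | ClC(=O)C[C@H](C)[C@@](C)(COCc1ccccc1)C=C | intermediate
15 | (7S,8S)-8-[(benzyloxy)methyl]-7,8-dimethyl-2-(triethylsilyloxy)deca-1,9-dien-3-yn-5-one | C=C(O[Si](CC)(CC)CC)C#CC(=O)C[C@H](C)[C@@](C)(COCc1ccccc1)C=C | intermediate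
16 | (5R,7S,8S)-8-[(benzyloxy)methyl]-7,8-dimethyl-2-(triethylsilyloxy)deca-1,9-dien-3-yn-5-ol | C=C(O[Si](CC)(CC)CC)C#C[C@H](O)C[C@H](C)[C@@](C)(COCc1ccccc1)C=C | intermediate
17 | methanesulfonate of 16 | C=C(O[Si](CC)(CC)CC)C#C[C@H](OS(C)(=O)=O)C[C@H](C)[C@@](C)(COCc1ccccc1)C=C | intermediate
18 | (Ra,7S,8S)-8-[(benzyloxy)methyl]-3,7,8-trimethyl-2-(triethylsilyloxy)deca-1,3,4,9-tetraene | C=C(O[Si](CC)(CC)CC)C(C)=[C@]=C([H])C[C@H](C)[C@@](C)(COCc1ccccc1)C=C | intermediate
19 | (1R,2S,8aR)-1-[(benzyloxy)methyl]-1,2,5-trimethyl-6-(triethylsilyloxy)-1,2,3,7,8,8a-hexahydronaphthalene (descriptor at C9 changes from S to R by ranking only) | c3ccccc3COC[C@@]1(C)[C@@H]2CCC(O[Si](CC)(CC)CC)=C(C)C2=CC[C@@H]1C | intermediate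
20 | lithium dienolate from 19 | c3ccccc3COC[C@@]1(C)[C@@H]2CCC(O[Li])=C(C)C2=CC[C@@H]1C | intermediate
21 | (4aR,5R,6S)-5-[(benzyloxy)methyl]-1,1,5,6-tetramethyl-3,4,4a,5,6,7-hexahydronaphthalen-2(1H)-one | c3ccccc3COC[C@@]1(C)[C@@H]2CCC(=O)C(C)(C)C2=CC[C@@H]1C | intermediate
22 | (2S,4aR,5R,6S)-5-[(benzyloxy)methyl]-1,1,5,6-tetramethyl-1,2,3,4,4a,5,6,7-octahydronaphthalen-2-ol | c3ccccc3COC[C@@]1(C)[C@@H]2CC[C@H](O)C(C)(C)C2=CC[C@@H]1C | intermediate
23 | (2S,4aR,5R,6S)-5-(hydroxymethyl)-1,1,5,6-tetramethyl-1,2,3,4,4a,5,6,7-octahydronaphthalen-2-ol | OC[C@@]1(C)[C@@H]2CC[C@H](O)C(C)(C)C2=CC[C@@H]1C | intermediate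
24 | isofraxidin (7-hydroxy-6,8-dimethoxy-2H-chromen-2-one) | COc1cc2ccc(=O)oc2c(OC)c1O | starting material
25 | CNP0110107.1 | COc1cc2ccc(=O)oc2c(OC)c1OC[C@@]1(C)[C@@H]2CC[C@H](O)C(C)(C)C2=CC[C@@H]1C | target

Total step count: 16
Longest linear sequence: 15 (steps 1 to 6 and 8 to 16)

Steps most likely to fail

**Step 12.** The unactivated, neopentyl-type vinyl group may add too slowly. Loss of the silyl group, oligomerization of the siloxydiene, or an allene–alkene (2+2) or ene pathway could then compete at the temperature needed. The fallback sets out from 18 and comes back at 19. It replaces the pericyclic closure by a metal-templated (4+2) cycloaddition of the kind known for unactivated diene–ene and vinylallene substrates. [RhCl(cod)]2 with P[OCH(CF3)2]3 (monovalent rhodium) in THF at 25 to 60 °C binds the diene and the alkene, closes a rhodacycle and releases 19 by reductive elimination. The short tether still brings the alkene to the diene face that carries C7. No new isolable compound is made (F0).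

**Step 16.** Substitution at the neopentyl carbon C11 may be so slow that the reagent is consumed, or that the C3 hydroxyl is activated and eliminated. The fallback sets out from 23 and comes back at 25, and it separates activation from substitution. Tf2O (1.0 equiv) with 2,6-di-tert-butylpyridine in CH2Cl2 at −78 °C should sulfonylate only the primary hydroxyl and give the C11 triflate of diol 23, F1. This is treated at once with the cesium phenoxide of 24 (Cs2CO3, DMF, 0 °C to rt). The far better leaving group should allow SN2 at the neopentyl centre before any skeletal migration.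

**Step 14.** Facial selectivity may be poor, because the sp2 carbon C5 removes one axial hydrogen from the β face and the axial C4 methyl group hinders the equatorial approach. The equatorial 3α alcohol could then dominate. The fallback sets out from 21 and comes back at 22. It changes from substrate control to catalyst control with a Corey–Bakshi–Shibata reduction, using (R)-Me-CBS oxazaborolidine and BH3·SMe2 or catecholborane in toluene at −40 to 0 °C. The catalyst distinguishes the quaternary C4 (large) from the C2 methylene (small) and should deliver the (3S) alcohol. No new compound is made (F0).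

Further compounds
F0 | step 12 | none | none
F1 | step 16 | [(1R,2S,6S,8aR)-6-hydroxy-1,2,5,5-tetramethyl-1,2,3,5,6,7,8,8a-octahydronaphthalen-1-yl]methyl trifluoromethanesulfonate | FC(F)(F)S(=O)(=O)OC[C@@]1(C)[C@@H]2CC[C@H](O)C(C)(C)C2=CC[C@@H]1C
F0 | step 14 | none | none
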